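**Retrosynthetic overview**

1. The target is the hydrolytically opened form of 8-hydroxy-6-methoxy-3-undecylisocoumarin. Its carboxyl carbon (on ring C1) and the side-chain ketone carbon (on the CH2 at ring C6) stand 1,5 to each other and can be tied into a temporary 2-pyranone (enol lactone) ring fused to the benzene ring.
2. In that ring the chain carbon next to the ketone on the alkyl side is the exocyclic 3-methyl carbon. It is the terminus of a trienolate conjugated through C3=C4 and the arene to the lactone C=O, while the otherwise more acidic benzylic CH2 is locked as vinylic C4–H. This is the feature that makes the key step possible.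
3. Key disconnection: the exocyclic CH2–CH2(decyl) bond, made by C-alkylation of the dianion of 8-hydroxy-6-methoxy-3-methylisocoumarin (C11) with 1-iododecane, followed in the same flask by hydroxide opening of the lactone to the keto acid.
4. The methylisocoumarin comes from methyl 2,4-dimethoxy-6-methylbenzoate by lateral acylation with an acetyl Weinreb amide, acid enol-lactonisation and chelation-controlled 8-O-demethylation.
5. Ring order: the benzene ring is bought; the pyranone ring is closed in step 2 and opened again in step 4.

Key step: step 4

Remark: the target has no stereocentre; the open keto acid is assumed to survive brief cold acidification, since closure back to the isocoumarin needs dehydrating acid.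

**Route**

Step 1
Reactants: 1 methyl 2,4-dimethoxy-6-methylbenzoate; 2 N-methoxy-N-methylacetamide
Product: 5 methyl 2,4-dimethoxy-6-(2-oxopropyl)benzoate, via benzylic lithium anion 3 (not isolated), via lithium hemiaminal alkoxide 4 (not isolated)
Conditions: LDA (1.2 equiv), THF, −78 °C; then 2 (1.3 equiv), −78 to −20 °C; cold 1 M HCl
Reagents that add atoms: none
Why: Lateral (benzylic) lithiation of the o-toluate gives an ester-stabilised carbanion that is acylated by the Weinreb amide through a chelated tetrahedral adduct, which prevents over-addition and enolisation of the product before work-up (Weinreb ketone synthesis).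

Step 2
Reactants: 5 methyl 2,4-dimethoxy-6-(2-oxopropyl)benzoate
Product: 6 6,8-dimethoxy-3-methyl-1H-isochromen-1-one
Conditions: TsOH·H2O (0.2 equiv), toluene, reflux, 4 Å molecular sieves in a Soxhlet (removal of MeOH)
Reagents that add atoms: none
Why: Acid-catalysed enol-lactonisation, in which the arene-conjugated enol oxygen of the ketone attacks the ortho ester to close the six-membered ring, should be driven by removal of methanol and by the conjugation gained in the isocoumarin.

Step 3
Reactants: 6 6,8-dimethoxy-3-methyl-1H-isochromen-1-one
Product: 8 8-hydroxy-6-methoxy-3-methyl-1H-isochromen-1-one, via dichloroboron chelate 7 (not isolated)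
Conditions: BCl3 (1.2 equiv), CH2Cl2, −78 to 0 °C; then H2O
Reagents that add atoms: none
Why: Chelation-controlled ether cleavage: boron binds the lactone carbonyl and the peri 8-methoxy oxygen, chloride removes that methyl group to give a six-membered chelate, and the 6-methoxy group, which cannot chelate, should stay untouched.

Step 4
Reactants: 8 8-hydroxy-6-methoxy-3-methyl-1H-isochromen-1-one; 9 1-iododecane
Product: 12 2-hydroxy-4-methoxy-6-(2-oxotridecyl)benzoic acid (target), via dilithium dianion 10 (not isolated), via 3-undecylisocoumarin 11 (not isolated)
Conditions: 8 added to LDA (2.2 equiv), THF–DMPU, −78 to −40 °C; 9 (0.95 equiv), −78 to 0 °C; then LiOH (6 equiv), THF–H2O, 60 °C; 1 M HCl, 0 °C, to pH 2–3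
Reagents that add atoms: lithium hydroxide, [Li+].[OH-]
Why: Proposed new method: LDA should first take the phenol proton and then a proton of the 3-methyl group, giving dianion 10 whose carbanion is spread over the exocyclic carbon, C4, the arene and the lactone carbonyl oxygen (a benzo-fused pyranone trienolate); SN2 attack of the exocyclic terminus on 9 makes the CH2–CH2 bond and restores the isocoumarin, after which hydroxide adds to the lactone carbonyl and the enol lactone collapses to carboxylate plus ketone, so that the temporary ring delivers the target on acidification. The closest known reaction types are lateral metalation–alkylation of 6-methyl-2-pyranones (including the dianion of 4-hydroxy-6-methyl-2-pyranone) and of 6-methylsalicylate dianions, and the alkaline opening of isocoumarins to 2-(2-oxoalkyl)benzoic acids; what has not been shown is their combination on a 3-methylisocoumarin. No ring is closed (the pyranone ring is opened) and no stereocentre is formed. The step needs carbon alkylation at the exocyclic carbon rather than at C4 or at oxygen, and mono- rather than dialkylation. The first is secured because the last-formed carbanion is the most basic site of the dianion and only attack through the exocyclic terminus regenerates the fully conjugated isocoumarin, while the chelated lithium phenoxide is a poor nucleophile and also shields the lactone carbonyl from self-condensation. The second is served by limiting 9, low temperature and DMPU, which should make alkylation faster than proton transfer between product and dianion.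

**Compound list**

1 | methyl 2,4-dimethoxy-6-methylbenzoate | COC(=O)c1c(C)cc(OC)cc1OC | starting material
2 | N-methoxy-N-methylacetamide | CON(C)C(C)=O | starting material
3 | benzylic lithium anion of 1 (not isolated) | [Li+].[CH2-]c1cc(OC)cc(OC)c1C(=O)OC | intermediate
4 | lithium hemiaminal alkoxide from 3 and 2 (not isolated) | COC(=O)c1c(CC(C)([O-])N(C)OC)cc(OC)cc1OC.[Li+] | intermediate
5 | methyl 2,4-dimethoxy-6-(2-oxopropyl)benzoate | COC(=O)c1c(CC(C)=O)cc(OC)cc1OC | intermediate
6 | 6,8-dimethoxy-3-methyl-1H-isochromen-1-one | CC1=Cc2cc(OC)cc(OC)c2C(=O)O1 | intermediate
7 | 8-(dichloroboryloxy)-6-methoxy-3-methyl-1H-isochromen-1-one, boron chelated to the lactone C=O (not isolated) | CC1=Cc2cc(OC)cc(OB(Cl)Cl)c2C(=O)O1 | intermediate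
8 | 8-hydroxy-6-methoxy-3-methyl-1H-isochromen-1-one | CC1=Cc2cc(OC)cc(O)c2C(=O)O1 | intermediate
9 | 1-iododecane | CCCCCCCCCCI | starting material
10 | dilithium dianion of 8, phenoxide plus exocyclic carbanion (not isolated) | [Li+].[Li+].[CH2-]C1=Cc2cc(OC)cc([O-])c2C(=O)O1 | intermediate
11 | 8-hydroxy-6-methoxy-3-undecyl-1H-isochromen-1-one, present in the flask as its lithium phenoxide (not isolated) | CCCCCCCCCCCC1=Cc2cc(OC)cc(O)c2C(=O)O1 | intermediate
12 | 2-hydroxy-4-methoxy-6-(2-oxotridecyl)benzoic acid | CCCCCCCCCCCC(=O)Cc1cc(OC)cc(O)c1C(=O)O | target

**Summary**

Total step count: 4. Longest linear sequence: 4 steps (1 → 5 → 6 → 8 → 12).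

**Steps most likely to fail**

1. Step 4 (proposed new method). What may go wrong: incomplete second deprotonation, proton transfer between the alkylated product and the dianion leading to dialkylation, or alkylation through C4 or oxygen instead of the exocyclic carbon. The fallback uses known chemistry and makes the same carbon–carbon connection as a C=C bond at a higher oxidation level; it sets out from 6 and comes back at 11. Riley oxidation of the 3-methyl group of 6 (SeO2, dioxane, reflux) should give 6,8-dimethoxy-1-oxo-1H-isochromene-3-carbaldehyde F1. Wittig olefination with the ylide from decyltriphenylphosphonium bromide (NaHMDS, THF, −78 °C) should give 6,8-dimethoxy-3-[(Z)-undec-1-en-1-yl]-1H-isochromen-1-one F2. Hydrogenation of the disubstituted alkene with Wilkinson's catalyst (H2, RhCl(PPh3)3, benzene–EtOH), which should spare the trisubstituted enol-lactone double bond, should give 6,8-dimethoxy-3-undecyl-1H-isochromen-1-one F3. BCl3 as in step 3 should then give 11, which is isolated this time and opened with LiOH as in the second half of step 4 to give 12.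

2. Step 2. What may go wrong: incomplete enol-lactonisation of the hindered ester, or acid-promoted self-condensation of the ketone before ring closure. The fallback sets out from 5 and comes back at 6. Hydrolysis of the hindered ester (KOH, DMSO–H2O, 80 °C) should give 2,4-dimethoxy-6-(2-oxopropyl)benzoic acid F4, and classical cyclodehydration of this keto acid with acetic anhydride at reflux should give 6.

3. Step 3. What may go wrong: loss of selectivity, with cleavage of both methyl ethers, or Lewis-acid attack on the enol lactone. The fallback sets out from 6 and comes back at 8. Exhaustive demethylation (BBr3, CH2Cl2, −78 °C to rt) should give 6,8-dihydroxy-3-methyl-1H-isochromen-1-one F5. Methylation with MeI (1 equiv) and K2CO3 in acetone should then alkylate only the 6-hydroxyl, because the 8-hydroxyl is hydrogen-bonded to the lactone carbonyl, and give 8.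

**Further compounds**

F1 | step 4 | 6,8-dimethoxy-1-oxo-1H-isochromene-3-carbaldehyde | O=CC1=Cc2cc(OC)cc(OC)c2C(=O)O1
F2 | step 4 | 6,8-dimethoxy-3-[(Z)-undec-1-en-1-yl]-1H-isochromen-1-one | CCCCCCCCC/C=C\C1=Cc2cc(OC)cc(OC)c2C(=O)O1
F3 | step 4 | 6,8-dimethoxy-3-undecyl-1H-isochromen-1-one | CCCCCCCCCCCC1=Cc2cc(OC)cc(OC)c2C(=O)O1
F4 | step 2 | 2,4-dimethoxy-6-(2-oxopropyl)benzoic acid | CC(=O)Cc1cc(OC)cc(OC)c1C(=O)O
F5 | step 3 | 6,8-dihydroxy-3-methyl-1H-isochromen-1-one | CC1=Cc2cc(O)cc(O)c2C(=O)O1
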